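Time came first: Sunday's readings barely moved after 4.00 d and Monday's after 4.00 d, yet the two runs came to rest at different splits.

the same everywhere: gas 12 mM (held)
- Sunday's: substrate 0.12 M; run made earlier
- Monday's: substrate 0.46 M; run made earlier
- flask: substrate 0.23 M; time 15 d

| run | time / d | product / % | intermediate / % |
|---|---|---|---|
| Sunday's | 1.25 | 46.3 | 25.3 |
| Sunday's | 1.67 | 53.4 | 27.7 |
| Sunday's | 3.00 | 61.7 | 34.2 |
| Sunday's | 4.00 | 63.1 | 33.9 |
| Sunday's | 6.00 | 63.0 | 34.5 |
| Sunday's | 10.0 | 63.4 | 34.2 |
| Sunday's | 15.0 | 64.3 | 35.6 |
| Monday's | 2.00 | 34.4 | 41.9 |
| Monday's | 4.00 | 41.6 | 54.6 |
| Monday's | 6.00 | 41.9 | 55.5 |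
| Monday's | 8.00 | 41.6 | 56.1 |
| Monday's | 10.0 | 42.0 | 57.1 |
| Monday's | 12.0 | 40.9 | 56.2 |
| Monday's | 15.0 | 41.0 | 56.2 |

(each reading ± 0.5 percentage points)

- at the start none of the gas is in solution
- the reaction counts as stopped when no species that holds the substrate changes by six tenths of a point or more over the second half of the time

- which holds at 15 d: what has brought the reaction to rest, or that it has not come to rest (forward and back rates have come level / it is still moving)
- product at 15 d, in percent of the substrate charged
- intermediate at 15 d, in percent of the substrate charged

Averaged from the start to the first reading, product rose as a fraction of the charge at 0.370 d⁻¹ on Sunday and 0.172 d⁻¹ on Monday. I looked for what slowed it. The charge times the square of the product fraction, over the intermediate fraction, read 0.141 M late on Sunday and 0.142 M late on Monday, although the charges differed by a factor of 3.83. I carried their mean, 0.141 M, as the rest quotient, an equilibrium constant as read from the runs.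

I took the net rate to be the forward rate times one minus the running quotient over this value. In Sunday's run that factor read 0.281 at 1.25 d and 0.0558 at 3.00 d, a further fall by a factor of 5.04. The slowing ends in a standstill where the factor reaches nothing, and both runs read flat sooner than 15 d.

Those late readings left 2.35 % of the charge, on average, in neither form. With that remainder, I reckoned 52.6 % product and 45.0 % intermediate for the flask.

The forecast said forward and back rates have come level, with product 52.5 % and intermediate 45.3 %, on this ground: “A single constant across both runs indicates true equilibrium”. My product and the forecast's differed by 0.10 percentage points, and my intermediate stood 0.30 points lower.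

The flask gave forward and back rates have come level, with product 52.7 % and intermediate 45.6 %.

    gas ⇌ partner, rate k1*(csat - [partner]) (kL = 0.0251 min⁻¹)
    intermediate ⇌ product + by-product (K = 0.140 M, k = 0.00227 min⁻¹)
    substrate + partner ⇌ intermediate (K = 2510 L mol⁻¹, k = 0.0823 L mol⁻¹ min⁻¹)
    partner → decomposed reagent (k = 0.00367 min⁻¹)

Held against my 0.141 M, the flask's ending made the factor 0.0104. In the flask, the forward half-life of intermediate by its split into product and by-product, the way back not counted, was 0.21 d, shorter than the 15 d. For the forecast's product to fail in this flask, a reading at 2.20 d puts product 5 points off, as does a charge of 0.310 M. For the neighbouring flask charged with 0.39 M, the rest quotient gives 44.1 % product and 53.6 % intermediate; that flask gave 44.0 % and 53.9 %.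

The earlier runs and the new flask come from a simulation on assumed constants; the scatter is artificial.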